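**Retrosynthetic overview**

1. Numbering: ring C1(=CH2)–C2–C3–C4(OH)–C5(Me2)–C6(H); chain C7–C15; the pyrone sits on C15.
2. C15–C3(pyrone) is made last, by Pd-catalysed (Tsuji–Trost) C-allylation of 4-hydroxy-6-methyl-2-pyrone with the C20 allylic carbonate.
3. C7–C8 comes from alkylation of a ring sulfone carbanion (C7) with (2E,6E)-8-bromogeranyl acetate, then reductive desulfonylation; both E-trisubstituted alkenes are bought with geranyl acetate.
4. The only ring is closed at C1–C6 by a hydrostannylative 6-exo-trig vinyl-radical cyclisation of an acyclic 1,7-enyne vinyl sulfone. The terminal alkyne becomes C1 and the exocyclic =CH2, C6 is set cis to C4–O across the C5 gem-dimethyl, and the CH2SO2Ph arm is C7.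
5. The acyclic precursor gets its C4–C5 bond and the C4 stereocentre by Brown reverse prenylation of pent-4-ynal; the vinyl group is then cut to the aldehyde and olefinated to the vinyl sulfone.

Key step: step 5

Remark: the target SMILES is read as 4S,6R with the C4 hydroxyl and the C6 chain cis; compounds 1, 2 (THF solution), 7, 12 and 19 are taken as catalogue items.

**Step 1**
Reactants: 1 pent-4-ynal; 2 prenylmagnesium chloride (3-methylbut-2-enylmagnesium chloride)
Product: 4 (4S)-3,3-dimethyloct-1-en-7-yn-4-ol, via diisopinocampheylborinate ester 3 (not isolated)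
Conditions: (+)-Ipc2BOMe [from (−)-α-pinene], 2, Et2O, 0 °C → rt; then 1, −78 °C; then 3 M NaOH, 30% H2O2
Reagents that add atoms: none
Why: Brown asymmetric allylboration, in which the B-prenyl borane adds through a closed chair transition state by its γ-carbon, so that the C4–C5 bond, the quaternary CMe2 and a terminal vinyl group form together, and the Ipc groups of the (−)-α-pinene series should direct attack to the Re face of 1 and set C4 as S (same sense as the allyl and crotyl reagents of this series).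

**Step 2**
Reactants: 4 (4S)-3,3-dimethyloct-1-en-7-yn-4-ol
Product: 5 triethyl{[(4S)-3,3-dimethyloct-1-en-7-yn-4-yl]oxy}silane
Conditions: TESOTf, 2,6-lutidine, CH2Cl2, −78 → 0 °C
Reagents that add atoms: triethylsilyl triflate, CC[Si](CC)(CC)OS(=O)(=O)C(F)(F)F
Why: Silyl triflate silylation of a hindered secondary alcohol, which touches no stereocentre and blocks retro-aldol cleavage in steps 3 and 4.

**Step 3**
Reactants: 5 triethyl{[(4S)-3,3-dimethyloct-1-en-7-yn-4-yl]oxy}silane
Product: 6 (3S)-2,2-dimethyl-3-[(triethylsilyl)oxy]hept-6-ynal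
Conditions: O3, CH2Cl2/MeOH, −78 °C (Sudan III end point); then Me2S, −78 °C → rt
Reagents that add atoms: ozone, [O-][O+]=O
Why: Chemoselective ozonolysis, since the monosubstituted alkene reacts far faster with ozone than the terminal alkyne, and reductive work-up gives the non-enolisable α-quaternary aldehyde.

**Step 4**
Reactants: 6 (3S)-2,2-dimethyl-3-[(triethylsilyl)oxy]hept-6-ynal; 7 diethyl [(phenylsulfonyl)methyl]phosphonate
Product: 8 triethyl{[(1E,4S)-3,3-dimethyl-1-(phenylsulfonyl)oct-1-en-7-yn-4-yl]oxy}silane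
Conditions: NaH, THF, 0 °C; then 6, 0 °C → rt
Reagents that add atoms: none
Why: Horner–Wadsworth–Emmons olefination with a sulfonyl-stabilised phosphonate anion, which is E-selective and cannot epimerise the α-quaternary aldehyde.

**Step 5**
Reactants: 8 triethyl{[(1E,4S)-3,3-dimethyl-1-(phenylsulfonyl)oct-1-en-7-yn-4-yl]oxy}silane
Product: 11 (1S,3R)-2,2-dimethyl-4-methylidene-3-[(phenylsulfonyl)methyl]cyclohexan-1-ol, via vinylstannane 9 (not isolated), via triethylsilyl ether 10 (not isolated)
Conditions: Bu3SnH (1.3 equiv, syringe pump), AIBN (0.2 equiv), PhH (0.01 M), 80 °C; concentrate; then TsOH·H2O (1.5 equiv), CH2Cl2/MeOH, 0 °C → rt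
Reagents that add atoms: none
Why: Bu3Sn• adds reversibly to the terminal alkyne carbon of 8, the β-stannyl vinyl radical at C1 closes onto C6 (the β-carbon of the vinyl sulfone), and the sulfone-stabilised C7 radical takes H from Bu3SnH to carry the chain; TsOH then cleaves the C–Sn bond by ipso-protonation to give the exocyclic C1=CH2 and, in MeOH, removes the TES group. The closest known reaction type is the Stork/Oshima hydrostannylative radical cyclisation of 1,n-enynes onto electron-poor alkenes followed by protodestannylation. The one ring of the target closes in the 6-exo-trig mode at C1–C6. C6 is set by 1,3-induction from C4 across the C5 gem-dimethyl: a chair-like transition state with the C4 silyloxy group and the C6=C7 arm both pseudo-equatorial should give the 4,6-cis ring, i.e. 4S,6R. The step needs exo over 7-endo closure, which the polarity of the vinyl sulfone secures, and cyclisation over open-chain hydrostannation, which high dilution and slow hydride addition secure. Both alkene isomers of 8 would converge on the same C7 radical, so the geometry from step 4 is not critical.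

**Step 6**
Reactants: 12 geranyl acetate
Product: 13 (2E,6E)-8-hydroxy-3,7-dimethylocta-2,6-dien-1-yl acetate
Conditions: SeO2 (0.3 equiv), t-BuOOH (3 equiv), salicylic acid (cat.), CH2Cl2, rt
Reagents that add atoms: tert-butyl hydroperoxide, CC(C)(C)OO
Why: Sharpless catalytic SeO2/t-BuOOH allylic oxidation (ene reaction then [2,3]-sigmatropic shift), which is selective for the E-methyl group of the terminal trisubstituted alkene.

**Step 7**
Reactants: 13 (2E,6E)-8-hydroxy-3,7-dimethylocta-2,6-dien-1-yl acetate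
Product: 14 (2E,6E)-8-bromo-3,7-dimethylocta-2,6-dien-1-yl acetate
Conditions: CBr4, PPh3, CH2Cl2, −20 → 0 °C
Reagents that add atoms: carbon tetrabromide, BrC(Br)(Br)Br
Why: Appel bromination of a primary allylic alcohol under neutral conditions, an SN2 displacement without allylic transposition that keeps the E geometry.

**Step 8**
Reactants: 11 (1S,3R)-2,2-dimethyl-4-methylidene-3-[(phenylsulfonyl)methyl]cyclohexan-1-ol; 14 (2E,6E)-8-bromo-3,7-dimethylocta-2,6-dien-1-yl acetate
Product: 15 (2E,6E)-9-[(1R,3S)-3-hydroxy-2,2-dimethyl-6-methylidenecyclohexyl]-3,7-dimethyl-9-(phenylsulfonyl)nona-2,6-dien-1-yl acetate (both C9 epimers)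
Conditions: n-BuLi (2.1 equiv), THF/DMPU, −78 → −30 °C; then 14, −78 → −40 °C
Reagents that add atoms: none
Why: Alkylation of an α-sulfonyl carbanion (as the O,C-dianion) by SN2 displacement on a primary allylic bromide, which should form C7–C8 without touching either E-alkene; the new C7 centre is removed in step 9.

**Step 9**
Reactants: 15 (2E,6E)-9-[(1R,3S)-3-hydroxy-2,2-dimethyl-6-methylidenecyclohexyl]-3,7-dimethyl-9-(phenylsulfonyl)nona-2,6-dien-1-yl acetate
Product: 17 (2E,6E)-9-[(1R,3S)-3-hydroxy-2,2-dimethyl-6-methylidenecyclohexyl]-3,7-dimethylnona-2,6-dien-1-ol, via hydroxy sulfone 16 (not isolated)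
Conditions: K2CO3 (0.2 equiv), MeOH, rt; then 6% Na(Hg) (excess), MeOH/THF, 0 °C → rt
Reagents that add atoms: none
Why: Base-catalysed methanolysis of the acetate followed by single-electron reductive desulfonylation of the alkyl phenyl sulfone (Julia-type Na/Hg cleavage), which leaves the isolated alkenes and both alcohols untouched.

**Step 10**
Reactants: 17 (2E,6E)-9-[(1R,3S)-3-hydroxy-2,2-dimethyl-6-methylidenecyclohexyl]-3,7-dimethylnona-2,6-dien-1-ol
Product: 18 (2E,6E)-9-[(1R,3S)-3-hydroxy-2,2-dimethyl-6-methylidenecyclohexyl]-3,7-dimethylnona-2,6-dien-1-yl methyl carbonate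
Conditions: ClCO2Me (1.1 equiv), pyridine, CH2Cl2, −20 °C
Reagents that add atoms: methyl chloroformate, COC(=O)Cl
Why: Acylation with a chloroformate, which should be selective for the unhindered primary allylic alcohol over the secondary C4 alcohol next to the quaternary C5.

**Step 11**
Reactants: 18 (2E,6E)-9-[(1R,3S)-3-hydroxy-2,2-dimethyl-6-methylidenecyclohexyl]-3,7-dimethylnona-2,6-dien-1-yl methyl carbonate; 19 4-hydroxy-6-methyl-2H-pyran-2-one
Product: 20 sartorypyrone D, 4-hydroxy-3-{(2E,6E)-9-[(1R,3S)-3-hydroxy-2,2-dimethyl-6-methylidenecyclohexyl]-3,7-dimethylnona-2,6-dien-1-yl}-6-methyl-2H-pyran-2-one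
Conditions: 19 (2.5 equiv), Pd(PPh3)4 (5 mol %), THF, rt → 40 °C
Reagents that add atoms: none
Why: Tsuji–Trost allylation, in which ionisation of the carbonate gives a π-allyl palladium complex and methoxide that deprotonates 19, and the soft C3 nucleophile should attack the unsubstituted allyl terminus (O-allylation is reversible under Pd) to give the linear 2E product, with excess 19 suppressing double allylation.

**Compound list**

1 | pent-4-ynal | C#CCCC=O | starting material
2 | prenylmagnesium chloride | CC(C)=CC[Mg]Cl | starting material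
3 | (4S)-3,3-dimethyloct-1-en-7-yn-4-yl diisopinocampheylborinate | C#CCC[C@H](OB([C@H]1C[C@H]2C[C@@H]([C@@H]1C)C2(C)C)[C@H]1C[C@H]2C[C@@H]([C@@H]1C)C2(C)C)C(C)(C)C=C | intermediate
4 | (4S)-3,3-dimethyloct-1-en-7-yn-4-ol | C#CCC[C@H](O)C(C)(C)C=C | intermediate
5 | triethyl{[(4S)-3,3-dimethyloct-1-en-7-yn-4-yl]oxy}silane | C#CCC[C@H](O[Si](CC)(CC)CC)C(C)(C)C=C | intermediate
6 | (3S)-2,2-dimethyl-3-[(triethylsilyl)oxy]hept-6-ynal | C#CCC[C@H](O[Si](CC)(CC)CC)C(C)(C)C=O | intermediate
7 | diethyl [(phenylsulfonyl)methyl]phosphonate | CCOP(=O)(CS(=O)(=O)c1ccccc1)OCC | starting material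
8 | triethyl{[(1E,4S)-3,3-dimethyl-1-(phenylsulfonyl)oct-1-en-7-yn-4-yl]oxy}silane | C#CCC[C@H](O[Si](CC)(CC)CC)C(C)(C)/C=C/S(=O)(=O)c1ccccc1 | intermediate
9 | exocyclic vinylstannane of 10 (Bu3Sn on the exocyclic CH, expected mainly E, i.e. anti to C6) | CCCC[Sn](CCCC)(CCCC)/C=C1\CC[C@H](O[Si](CC)(CC)CC)C(C)(C)[C@@H]1CS(=O)(=O)c1ccccc1 | intermediate
10 | triethyl{[(1S,3R)-2,2-dimethyl-4-methylidene-3-[(phenylsulfonyl)methyl]cyclohexyl]oxy}silane | C=C1CC[C@H](O[Si](CC)(CC)CC)C(C)(C)[C@@H]1CS(=O)(=O)c1ccccc1 | intermediate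
11 | (1S,3R)-2,2-dimethyl-4-methylidene-3-[(phenylsulfonyl)methyl]cyclohexan-1-ol | C=C1CC[C@H](O)C(C)(C)[C@@H]1CS(=O)(=O)c1ccccc1 | intermediate
12 | geranyl acetate | CC(C)=CCC/C(C)=C/COC(C)=O | starting material
13 | (2E,6E)-8-hydroxy-3,7-dimethylocta-2,6-dien-1-yl acetate | OC/C(C)=C/CC/C(C)=C/COC(C)=O | intermediate
14 | (2E,6E)-8-bromo-3,7-dimethylocta-2,6-dien-1-yl acetate | BrC/C(C)=C/CC/C(C)=C/COC(C)=O | intermediate
15 | (2E,6E)-9-[(1R,3S)-3-hydroxy-2,2-dimethyl-6-methylidenecyclohexyl]-3,7-dimethyl-9-(phenylsulfonyl)nona-2,6-dien-1-yl acetate (C9 epimers) | C=C1CC[C@H](O)C(C)(C)[C@@H]1C(C/C(C)=C/CC/C(C)=C/COC(C)=O)S(=O)(=O)c1ccccc1 | intermediate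
16 | (2E,6E)-9-[(1R,3S)-3-hydroxy-2,2-dimethyl-6-methylidenecyclohexyl]-3,7-dimethyl-9-(phenylsulfonyl)nona-2,6-dien-1-ol (C9 epimers) | C=C1CC[C@H](O)C(C)(C)[C@@H]1C(C/C(C)=C/CC/C(C)=C/CO)S(=O)(=O)c1ccccc1 | intermediate
17 | (2E,6E)-9-[(1R,3S)-3-hydroxy-2,2-dimethyl-6-methylidenecyclohexyl]-3,7-dimethylnona-2,6-dien-1-ol | C=C1CC[C@H](O)C(C)(C)[C@@H]1CC/C(C)=C/CC/C(C)=C/CO | intermediate
18 | (2E,6E)-9-[(1R,3S)-3-hydroxy-2,2-dimethyl-6-methylidenecyclohexyl]-3,7-dimethylnona-2,6-dien-1-yl methyl carbonate | C=C1CC[C@H](O)C(C)(C)[C@@H]1CC/C(C)=C/CC/C(C)=C/COC(=O)OC | intermediate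
19 | 4-hydroxy-6-methyl-2H-pyran-2-one | Cc1cc(O)cc(=O)o1 | starting material
20 | sartorypyrone D | C=C1CC[C@H](O)C(C)(C)[C@@H]1CC/C(C)=C/CC/C(C)=C/Cc1c(O)cc(C)oc1=O | target

**Step count and risks**

Total steps: 11. Longest linear sequence: 9 (steps 1–5, then 8–11).

Step 5 is the most likely to fail. The facial discrimination in the 6-exo closure may be incomplete, the vinyl radical may be reduced by Bu3SnH before it closes, or the stannyl radical may add to the vinyl sulfone and expel the sulfonyl group. The fallback sets out from 8 and leaves the radical manifold for a closed-shell one, a Pd-catalysed reductive enyne cyclisation (Pd2(dba)3·CHCl3, P(o-tol)3, AcOH, Et3SiH, toluene, rt). H–Pd should add across the alkyne with Pd at C1, the vinyl sulfone should insert syn in the 6-exo mode, and the silane should cleave the C7–Pd bond. This gives triethylsilyl ether 10 without tin, and acid methanolysis (TsOH, MeOH) comes back to the route at 11. The fallback makes no compound outside the list (F0).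

Step 8 is the second risk. The hindered dianion may alkylate slowly, so that attack on the acetate or proton transfer from the allylic bromide competes. The fallback sets out from 7, 14 and 6 and makes the C7–C8 bond earlier, on the doubly activated carbon of the phosphonate. Alkylation of 7 with 14 (NaH, THF/DMF, 0 °C) should give diethyl [(3E,7E)-9-acetoxy-3,7-dimethyl-1-(phenylsulfonyl)nona-3,7-dien-1-yl]phosphonate F1. Horner–Wadsworth–Emmons reaction of F1 with aldehyde 6 should give the trisubstituted vinyl sulfone enyne (2E,6E,12S)-3,7,11,11-tetramethyl-9-(phenylsulfonyl)-12-[(triethylsilyl)oxy]hexadeca-2,6,9-trien-15-yn-1-yl acetate F2, whose 9E/9Z isomers are both usable. The conditions of step 5 then close the ring onto F2 through a tertiary α-sulfonyl radical at C7, by way of the exocyclic vinylstannane F3. Protodestannylation gives the triethylsilyl ether of 15 F4, and the same acid treatment cleaves the silyl ether, so the fallback comes back to the route at 15.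

Step 11 is the third risk. Regiocontrol in the capture of the π-allyl complex may be lost (branched or O-allyl product, double allylation at C3), or syn/anti isomerisation of the π-allyl complex may erode the 2E geometry. The fallback sets out from 17 and builds the pyrone on the chain instead of allylating it. Appel bromination of the primary allylic alcohol (CBr4, PPh3, −30 °C) should give (1S,3R)-3-[(3E,7E)-9-bromo-3,7-dimethylnona-3,7-dien-1-yl]-2,2-dimethyl-4-methylidenecyclohexan-1-ol F5. SN2 C-alkylation of ethyl sodioacetoacetate, which retains the alkene geometry, should give ethyl (4E,8E)-2-acetyl-11-[(1R,3S)-3-hydroxy-2,2-dimethyl-6-methylidenecyclohexyl]-5,9-dimethylundeca-4,8-dienoate F6. The polyanion (LDA, 3.2 equiv, which also covers the free C4 hydroxyl) is acetylated at the γ-carbon with N-methoxy-N-methylacetamide to ethyl (4E,8E)-11-[(1R,3S)-3-hydroxy-2,2-dimethyl-6-methylidenecyclohexyl]-5,9-dimethyl-2-(3-oxobutanoyl)undeca-4,8-dienoate F7. DBU in toluene at reflux should lactonise F7 to the 4-hydroxy-2-pyrone, so the fallback comes back to the route at 20.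

**Further compounds**

F0 | step 5 | none | none
F1 | step 8 | diethyl [(3E,7E)-9-acetoxy-3,7-dimethyl-1-(phenylsulfonyl)nona-3,7-dien-1-yl]phosphonate | CCOP(=O)(OCC)C(C/C(C)=C/CC/C(C)=C/COC(C)=O)S(=O)(=O)c1ccccc1
F2 | step 8 | (2E,6E,12S)-3,7,11,11-tetramethyl-9-(phenylsulfonyl)-12-[(triethylsilyl)oxy]hexadeca-2,6,9-trien-15-yn-1-yl acetate (9E/9Z) | C#CCC[C@H](O[Si](CC)(CC)CC)C(C)(C)C=C(C/C(C)=C/CC/C(C)=C/COC(C)=O)S(=O)(=O)c1ccccc1
F3 | step 8 | exocyclic vinylstannane of F4 (Bu3Sn on the exocyclic CH, anti to C6) | CCCC[Sn](CCCC)(CCCC)/C=C1\CC[C@H](O[Si](CC)(CC)CC)C(C)(C)[C@@H]1C(C/C(C)=C/CC/C(C)=C/COC(C)=O)S(=O)(=O)c1ccccc1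
F4 | step 8 | triethylsilyl ether of 15 | C=C1CC[C@H](O[Si](CC)(CC)CC)C(C)(C)[C@@H]1C(C/C(C)=C/CC/C(C)=C/COC(C)=O)S(=O)(=O)c1ccccc1
F5 | step 11 | (1S,3R)-3-[(3E,7E)-9-bromo-3,7-dimethylnona-3,7-dien-1-yl]-2,2-dimethyl-4-methylidenecyclohexan-1-ol | C=C1CC[C@H](O)C(C)(C)[C@@H]1CC/C(C)=C/CC/C(C)=C/CBr
F6 | step 11 | ethyl (4E,8E)-2-acetyl-11-[(1R,3S)-3-hydroxy-2,2-dimethyl-6-methylidenecyclohexyl]-5,9-dimethylundeca-4,8-dienoate | C=C1CC[C@H](O)C(C)(C)[C@@H]1CC/C(C)=C/CC/C(C)=C/CC(C(C)=O)C(=O)OCC
F7 | step 11 | ethyl (4E,8E)-11-[(1R,3S)-3-hydroxy-2,2-dimethyl-6-methylidenecyclohexyl]-5,9-dimethyl-2-(3-oxobutanoyl)undeca-4,8-dienoate | C=C1CC[C@H](O)C(C)(C)[C@@H]1CC/C(C)=C/CC/C(C)=C/CC(C(=O)CC(C)=O)C(=O)OCC
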